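## The problem

The target 22 is a (2S)-flavan. Its resorcinol ring A (C4a to C8a) is fused to pyran ring C through O1–C8a and C4–C4a, has a free hydroxyl on C7 and hydrogen on C5 and C8, and carries a 1,3-diarylpropyl chain on C6. The chain begins with a doubly benzylic methine of R configuration that joins ring A to the 4-hydroxyphenyl ring D and runs through two methylenes to the 4-hydroxy-2-methoxyphenyl ring E; C2 carries the 5-hydroxy-2-methoxyphenyl ring B. The two stereocentres lie six bonds apart on opposite sides of ring A, so neither can direct the other and each needs its own external control element. Four phenols must end free while two aryl methyl ethers stay, which excludes any deprotection that cleaves methyl ethers. The O1–C2 bond is a benzylic aryl ether open to acid ionisation and hydrogenolysis, the methine is sensitive to strong base, and ring B is an easily oxidised hydroquinone monoether. Rings A and E are both 4-alkylresorcinol derivatives of similar nucleophilicity, so electrophilic functionalisation of ring A has to precede the arrival of ring E. The feature that opens the key step is ring A itself: O1 on C8a, a free C7 hydroxyl and no oxygen on C5 make up the 2',4'-dihydroxy-6'-deoxy pattern of the chalcones that type 2 chalcone isomerase closes to (2S)-flavanones, once a carbonyl is placed at C4.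

## Retrosynthesis

**22 back to 20 (no skeletal cut).** A carbonyl is added at C4, giving flavanone 20 by way of the benzylic alcohol 21. This costs two reductive steps, but it turns ring C into the product of a conjugate addition. The neighbouring options are closure of O1–C2 by substitution at an ionisable benzylic carbinol or formation of C4–C4a, and both put C2 at risk or need a regiochemical choice on ring A. The forward steps must reduce the ketone and cleave the C4–O bond without opening O1–C2.

**20 back to 19 (O1–C2).** Cutting O1–C2 gives the open chalcone 19. Ring C and C2 are removed together, and 19 has a single stereocentre and no protecting groups. The forward reaction is an oxa-Michael addition of the C8a oxygen to the enone that must be face-selective under catalyst control and faster than the racemic background closure. An isomerase is asked to do this on a substrate larger than its natural ones.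

**19 back to 15 and 17 (C2–C3, flavan numbering).** The enone comes from a Claisen–Schmidt condensation of methyl ketone 15 with aldehyde 17, followed by release of all phenols from 18. MOM ethers are used on every phenol, ring D included, because they survive organometallic reagents and strong base and fall together under mild acid that leaves the enone and the methyl ethers alone; benzyl ethers could not be removed next to the enone. Aldehyde 17 is one step from 16.

**15 back to 13 (C4a–acetyl).** The acetyl group is traced to an aryllithium made from bromide 13. Direct acylation of ring A would not distinguish it from ring E, so the bromine serves as a positional marker set earlier. The forward step needs a fast bromine–lithium exchange and a single acyl transfer.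

**13 back to 7 and 9 (ring E–chain bond, via 11).** The benzylic methylene next to ring E is traced to ketone 11, and 11 is cut between its carbonyl and ring E into Weinreb amide 7 and the aryl Grignard reagent from 9. A cross-coupling of an alkyl fragment with ring E would compete with the ring A bromide, which is why the carbonyl route is preferred. The deoxygenation must spare the C–Br bond and the MOM acetals, which points to an anionic hydrazone-based reduction instead of hydrogenolysis or ionic hydrogenation. Bromide 9 is one step from 8.

**7 back to 4 (C–Br, then lactone opening).** Amide 7 comes from phenol 6 by protection and 6 from 5 by bromination; 5 is the ring-opened form of lactone 4. Opening the lactone first frees the one phenol whose para position is the carbon that must carry the acetyl group, so bromination is directed there while ring D is only an ether and ring E is absent.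

**4 back to 2 and 3 (methine–ring D).** The methine stereocentre is cut at its bond to ring D, giving protected coumarin 2 and boronic acid 3; 2 is one step from 7-hydroxycoumarin 1. Asymmetric conjugate arylation of a coumarin has a documented sense of induction, and the lactone carbonyl later becomes the chain carbon that bonds to ring E. An open-chain enone would also serve but with a less secure facial assignment. The forward reaction has to overcome the low electrophilicity of a 7-alkoxycoumarin.

## Roads not taken

**Alternative 1:** Ring A is built last. The cut runs through C5–C6 and C4a–C8a: the silyloxy diene A1, which carries the methine and its two aryl groups, and the ethynyl ketone A2, which carries C2, C3 and C4, would combine in a Diels–Alder-type benzannulation. Loss of the methoxy and one silyloxy group as a silyl ether would aromatise the adduct to the resorcinol ketone A3, whose (3R)-silyloxy carbinol is then closed onto the C8a phenol with inversion.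
- Merits: the route is convergent, both stereocentres are made beforehand in separate fragments by established asymmetric methods, and the substitution pattern of ring A follows from the polarity of the two partners, so the ring A versus ring E problem that forces the bromination in the chosen route (5 to 6) does not arise. It also does not depend on an untested enzyme, and in that respect it is the safer plan.
- Weak points: A1 is a moisture-sensitive ketene acetal whose nucleophilic terminus carries a bulky branched substituent. A2 and A3 are β-silyloxy or β-hydroxy ketones that can eliminate to the chalcone, which would then close without control. The final closure is a substitution at a carbinol that is benzylic to an ortho-methoxyaryl ring and can ionise. The benzyl ethers must leave by hydrogenolysis next to O1–C2.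
- Comparison: the chosen plan sets against this a ring closure in which C2 is created directly, with no leaving group at an ionisable centre and no protecting groups present, and an aromatic ring A available from the first step.

**Alternative 2:** The cut is C4–C4a. The (S)-aryl propargyl ether A4 of the ring A phenol would cyclise under a cationic phosphine-gold catalyst by 6-endo attack of C4a on the activated alkyne, giving the 2H-chromene A5 with C2 carried through unchanged.
- Merits: the conditions are mild, the C2 stereocentre can come from an asymmetric alkynylation of the ring B aldehyde, and no C4 oxygen has to be removed. One hydrogenation of A5 would saturate C3–C4 and cleave the benzyl ethers, so the end game is shorter than steps 14 and 15 of the chosen route.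
- Weak points: the stereocentre of A4 is at once benzylic, propargylic and ether-bearing. Forming that ether from a phenol with clean inversion, and keeping it intact under a carbophilic Lewis acid, is uncertain. C4a and C8 are both ortho to the ether oxygen, so attack at C8 between the two oxygens would compete. 2-Aryl-2H-chromenes can lose configuration by electrocyclic ring opening.
- Comparison: the chosen plan is longer at the end but forms C2 in the ring-closing event under catalyst control and has no regiochemical choice on ring A at that stage.

**Alternative 3:** The cuts are C3–C4 and O1–C2. Acid dehydration of the salicyl alcohol A6 would release an ortho-quinone methide that adds across the vinyl group of styrene A7 under a chiral BINOL-derived N-triflylphosphoramide, closing ring C and giving the tetrabenzyl flavan A8 directly.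
- Merits: this is the most convergent road. Two bonds and ring C form in one step at the flavan oxidation level, and A8 is one debenzylation from 22, so it would clearly be shorter than the chosen route.
- Weak points: the methide derived from A6 is unsubstituted at its exocyclic carbon, which gives the chiral acid little to discriminate and leaves the intermediate prone to oligomerisation and to capture by the electron-rich ring E or by C8 of another molecule. A6 needs a regioselective one-carbon functionalisation of ring A at C4a, the same ring A versus ring E problem in another form. The last hydrogenolysis carries the O1–C2 risk that step 15 also has.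
- Comparison: both plans rest on a selective step without close precedent. The chosen plan offers an intramolecular closure with fixed regiochemistry, no competing intermolecular paths, and a catalyst whose face selectivity is intrinsic to the reaction class.

Key step: step 13

Assumptions: boronic acid 3 and aldehyde 16 are purchased. Alcohol 21 is drawn as the 2,4-cis (4S) isomer usually formed from flavanones; a trans isomer would serve equally, since C4 becomes a methylene in step 15.

## Route

Step 1
Reactants: 1 7-hydroxycoumarin (7-hydroxy-2H-chromen-2-one)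
Product: 2 7-(methoxymethoxy)-2H-chromen-2-one
Conditions: MOMCl, K2CO3, acetone, 0 °C to rt
Reagents that add atoms: chloromethyl methyl ether, COCCl
Why: O-alkylation of the acidic 7-hydroxyl (MOM acetal protection); the ether masks the phenol through the rhodium and organometallic steps and is cleaved by mild acid in step 12.

Step 2
Reactants: 2 7-(methoxymethoxy)-2H-chromen-2-one; 3 4-(methoxymethoxy)phenylboronic acid
Product: 4 (4R)-7-(methoxymethoxy)-4-[4-(methoxymethoxy)phenyl]-3,4-dihydro-2H-chromen-2-one
Conditions: Rh(acac)(C2H4)2 (3 mol%), (R)-SEGPHOS (3.3 mol%), 3 (3 equiv), 1,4-dioxane/H2O 10:1, 60 °C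
Reagents that add atoms: none
Why: Hayashi–Miyaura asymmetric conjugate addition: the aryl–rhodium species formed by transmetalation adds across C3=C4 and water protonates the rhodium enolate. (R)-SEGPHOS is the ligand known to give (R)-4-arylchroman-2-ones from coumarins with high enantioselectivity, and the same facial sense sets the R methine here (priorities C4a > ring D > C3 > H are unchanged).

Step 3
Reactants: 4 (4R)-7-(methoxymethoxy)-4-[4-(methoxymethoxy)phenyl]-3,4-dihydro-2H-chromen-2-one
Product: 5 (3R)-3-[2-hydroxy-4-(methoxymethoxy)phenyl]-N-methoxy-3-[4-(methoxymethoxy)phenyl]-N-methylpropanamide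
Conditions: MeNH(OMe)·HCl, iPrMgCl, THF, -20 to 0 °C
Reagents that add atoms: N,O-dimethylhydroxylamine hydrochloride, CNOC.Cl
Why: Weinreb aminolysis of the aryl ester (lactone) by the chloromagnesium amide; it frees the phenol that will direct the bromination and gives an acyl group that accepts only one aryl nucleophile. The stereocentre is β to the carbonyl and not affected; 5 should be used promptly to avoid relactonisation.

Step 4
Reactants: 5 (3R)-3-[2-hydroxy-4-(methoxymethoxy)phenyl]-N-methoxy-3-[4-(methoxymethoxy)phenyl]-N-methylpropanamide
Product: 6 (3R)-3-[5-bromo-2-hydroxy-4-(methoxymethoxy)phenyl]-N-methoxy-3-[4-(methoxymethoxy)phenyl]-N-methylpropanamide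
Conditions: NBS (1.0 equiv), MeCN, -20 to 0 °C, dark
Reagents that add atoms: N-bromosuccinimide, O=C1CCC(=O)N1Br
Why: Electrophilic aromatic bromination; the carbon para to the free hydroxyl and ortho to the MOM ether is the most activated and least hindered site of ring A, ring D is only an aryl ether, and ring E is not yet present.

Step 5
Reactants: 6 (3R)-3-[5-bromo-2-hydroxy-4-(methoxymethoxy)phenyl]-N-methoxy-3-[4-(methoxymethoxy)phenyl]-N-methylpropanamide
Product: 7 (3R)-3-[5-bromo-2,4-bis(methoxymethoxy)phenyl]-N-methoxy-3-[4-(methoxymethoxy)phenyl]-N-methylpropanamide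
Conditions: MOMCl, K2CO3, DMF, 0 °C to rt
Reagents that add atoms: chloromethyl methyl ether, COCCl
Why: O-alkylation of the phenoxide (MOM protection); this removes the acidic proton before the Grignard and lithiation steps and excludes relactonisation.

Step 6
Reactants: 8 4-bromo-3-methoxyphenol
Product: 9 1-bromo-2-methoxy-4-(methoxymethoxy)benzene
Conditions: MOMCl, K2CO3, acetone, rt
Reagents that add atoms: chloromethyl methyl ether, COCCl
Why: MOM protection of the ring E phenol so that the aryl bromide can be turned into a Grignard reagent.

Step 7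
Reactants: 7 (3R)-3-[5-bromo-2,4-bis(methoxymethoxy)phenyl]-N-methoxy-3-[4-(methoxymethoxy)phenyl]-N-methylpropanamide; 9 1-bromo-2-methoxy-4-(methoxymethoxy)benzene
Product: 11 (3R)-3-[5-bromo-2,4-bis(methoxymethoxy)phenyl]-1-[2-methoxy-4-(methoxymethoxy)phenyl]-3-[4-(methoxymethoxy)phenyl]propan-1-one, via aryl Grignard reagent 10 (not isolated)
Conditions: 9, Mg, cat. I2, THF, 50 °C; then 7, THF, 0 °C to rt
Reagents that add atoms: none
Why: Grignard formation followed by Weinreb ketone synthesis; the chelated tetrahedral adduct prevents a second addition, and an aryl Grignard reagent does not exchange with the ring A bromide at these temperatures.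

Step 8
Reactants: 11 (3R)-3-[5-bromo-2,4-bis(methoxymethoxy)phenyl]-1-[2-methoxy-4-(methoxymethoxy)phenyl]-3-[4-(methoxymethoxy)phenyl]propan-1-one
Product: 13 1-bromo-5-[(1R)-3-[2-methoxy-4-(methoxymethoxy)phenyl]-1-[4-(methoxymethoxy)phenyl]propyl]-2,4-bis(methoxymethoxy)benzene, via hydrazone 12 (not isolated)
Conditions: N2H4·H2O, KOH, diethylene glycol, 130 °C then 195 °C
Reagents that add atoms: none
Why: Wolff–Kishner reduction (Huang-Minlon variant): hydrazone 12 is deprotonated and loses N2 to leave the methylene. The path is anionic, so the aryl bromide and the base-stable MOM acetals should persist and no benzylic cation forms that could cyclise onto ring A or ring D; the stereocentre is β to the carbonyl and cannot enolise.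

Step 9
Reactants: 13 1-bromo-5-[(1R)-3-[2-methoxy-4-(methoxymethoxy)phenyl]-1-[4-(methoxymethoxy)phenyl]propyl]-2,4-bis(methoxymethoxy)benzene
Product: 15 1-{5-[(1R)-3-[2-methoxy-4-(methoxymethoxy)phenyl]-1-[4-(methoxymethoxy)phenyl]propyl]-2,4-bis(methoxymethoxy)phenyl}ethan-1-one, via aryllithium 14 (not isolated)
Conditions: n-BuLi, THF, -78 °C; then MeC(O)N(OMe)Me, -78 to 0 °C
Reagents that add atoms: N-methoxy-N-methylacetamide, CC(=O)N(C)OC
Why: Bromine–lithium exchange, much faster at -78 °C than any deprotonation, then acylation by a Weinreb amide, whose stable adduct releases the methyl ketone only on work-up; the acetyl group lands exactly where the bromine was.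

Step 10
Reactants: 16 5-hydroxy-2-methoxybenzaldehyde
Product: 17 2-methoxy-5-(methoxymethoxy)benzaldehyde
Conditions: MOMCl, K2CO3, acetone, rt
Reagents that add atoms: chloromethyl methyl ether, COCCl
Why: MOM protection of the ring B phenol so that the aldehyde is not deactivated as a phenoxide in the condensation and all five acetals can be removed together.

Step 11
Reactants: 15 1-{5-[(1R)-3-[2-methoxy-4-(methoxymethoxy)phenyl]-1-[4-(methoxymethoxy)phenyl]propyl]-2,4-bis(methoxymethoxy)phenyl}ethan-1-one; 17 2-methoxy-5-(methoxymethoxy)benzaldehyde
Product: 18 (2E)-3-[2-methoxy-5-(methoxymethoxy)phenyl]-1-{5-[(1R)-3-[2-methoxy-4-(methoxymethoxy)phenyl]-1-[4-(methoxymethoxy)phenyl]propyl]-2,4-bis(methoxymethoxy)phenyl}prop-2-en-1-one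
Conditions: KOH, EtOH/THF, rt
Reagents that add atoms: none
Why: Claisen–Schmidt condensation: the methyl ketone is the only enolisable carbonyl and the aldehyde cannot enolise; dehydration of the aldol gives the conjugated E enone.

Step 12
Reactants: 18 (2E)-3-[2-methoxy-5-(methoxymethoxy)phenyl]-1-{5-[(1R)-3-[2-methoxy-4-(methoxymethoxy)phenyl]-1-[4-(methoxymethoxy)phenyl]propyl]-2,4-bis(methoxymethoxy)phenyl}prop-2-en-1-one
Product: 19 (2E)-1-{2,4-dihydroxy-5-[(1R)-3-(4-hydroxy-2-methoxyphenyl)-1-(4-hydroxyphenyl)propyl]phenyl}-3-(5-hydroxy-2-methoxyphenyl)prop-2-en-1-one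
Conditions: 3 M HCl (aq), MeOH/THF, 45 °C, Ar
Reagents that add atoms: none
Why: Acid-catalysed cleavage of the five MOM acetals with transfer of the methylene unit to methanol; the enone, both methyl ethers and the methine are inert, and in a 6'-deoxychalcone the 2'-hydroxyl is hydrogen-bonded to the carbonyl, so acid-mediated ring closure should be slow on this time scale.

Step 13
Reactants: 19 (2E)-1-{2,4-dihydroxy-5-[(1R)-3-(4-hydroxy-2-methoxyphenyl)-1-(4-hydroxyphenyl)propyl]phenyl}-3-(5-hydroxy-2-methoxyphenyl)prop-2-en-1-one
Product: 20 (2S)-7-hydroxy-2-(5-hydroxy-2-methoxyphenyl)-6-[(1R)-3-(4-hydroxy-2-methoxyphenyl)-1-(4-hydroxyphenyl)propyl]-2,3-dihydro-4H-chromen-4-one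
Conditions: type 2 chalcone isomerase (recombinant, Medicago sativa), 50 mM potassium phosphate pH 7.5, 10% v/v DMSO, 25 °C, Ar
Reagents that add atoms: none
Why: Proposed new method: chalcone isomerase cyclisation (EC 5.5.1.6) is established for isoliquiritigenin-type 6'-deoxychalcones, which is the closest known reaction type, but not for a chalcone with a branched diarylpropyl group at C5' and a 2-methoxy-5-hydroxy ring B, and that extension is what is proposed. The enzyme binds the chalcone with the ketone polarised by active-site hydrogen bonds, the 2'-phenoxide (the future O1 on C8a) adds to the β-carbon of the enone, and the resulting enolate is protonated at C3 by water. Ring C closes in a 6-endo-trig oxa-Michael mode. C2 is set as S by the enzyme, which presents one face of the β-carbon to the phenoxide; the remote R methine has no influence. The step needs face selectivity over the racemic background closure, and the substrate secures it through its 2',4'-dihydroxy-6'-deoxy ring A: the 2'-OH to carbonyl hydrogen bond keeps the uncatalysed closure slow near neutral pH, and the same pattern is what type 2 enzymes recognise. The weak point, room for the C5' substituent, is met within the idea by screening several type 2 isomerases and the structurally unrelated bacterial isomerase of Eubacterium ramulus, with enlargement of the pocket by mutagenesis if required. Flavanone 20 is taken into step 14 without delay because retro-oxa-Michael opening would erode C2.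

Step 14
Reactants: 20 (2S)-7-hydroxy-2-(5-hydroxy-2-methoxyphenyl)-6-[(1R)-3-(4-hydroxy-2-methoxyphenyl)-1-(4-hydroxyphenyl)propyl]-2,3-dihydro-4H-chromen-4-one
Product: 21 (2S,4S)-2-(5-hydroxy-2-methoxyphenyl)-6-[(1R)-3-(4-hydroxy-2-methoxyphenyl)-1-(4-hydroxyphenyl)propyl]-3,4-dihydro-2H-chromene-4,7-diol
Conditions: NaBH4, CeCl3·7H2O, MeOH/THF, -20 °C
Reagents that add atoms: none
Why: Hydride 1,2-reduction of the aryl ketone under Luche conditions; CeCl3 activates the carbonyl and keeps the medium close to neutral, so base-induced ring opening that would scramble C2 should not compete. The 2,4-cis alcohol is expected as usual for flavanones, and its C4 configuration is removed in step 15.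

Step 15
Reactants: 21 (2S,4S)-2-(5-hydroxy-2-methoxyphenyl)-6-[(1R)-3-(4-hydroxy-2-methoxyphenyl)-1-(4-hydroxyphenyl)propyl]-3,4-dihydro-2H-chromene-4,7-diol
Product: 22 (2S)-2-(5-hydroxy-2-methoxyphenyl)-6-[(1R)-3-(4-hydroxy-2-methoxyphenyl)-1-(4-hydroxyphenyl)propyl]-3,4-dihydro-2H-chromen-7-ol
Conditions: H2 (1 atm), 10% Pd/C, AcOH, rt
Reagents that add atoms: none
Why: Catalytic hydrogenolysis of a benzylic alcohol: the C4 hydroxyl is ortho to O1 and para to the C7 hydroxyl, so in acetic acid it ionises readily and should be reduced faster than the cyclic O1–C2 ether; neither stereocentre takes part.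

## Compound list

1 | 7-hydroxycoumarin (7-hydroxy-2H-chromen-2-one) | O=c1ccc2ccc(O)cc2o1 | starting material
2 | 7-(methoxymethoxy)-2H-chromen-2-one | COCOc1ccc2ccc(=O)oc2c1 | intermediate
3 | 4-(methoxymethoxy)phenylboronic acid | COCOc1ccc(cc1)B(O)O | starting material
4 | (4R)-7-(methoxymethoxy)-4-[4-(methoxymethoxy)phenyl]-3,4-dihydro-2H-chromen-2-one | O=C1C[C@H](c2ccc(OCOC)cc2)c2ccc(OCOC)cc2O1 | intermediate
5 | (3R)-3-[2-hydroxy-4-(methoxymethoxy)phenyl]-N-methoxy-3-[4-(methoxymethoxy)phenyl]-N-methylpropanamide | CON(C)C(=O)C[C@H](c1ccc(OCOC)cc1)c1ccc(OCOC)cc1O | intermediate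
6 | (3R)-3-[5-bromo-2-hydroxy-4-(methoxymethoxy)phenyl]-N-methoxy-3-[4-(methoxymethoxy)phenyl]-N-methylpropanamide | CON(C)C(=O)C[C@H](c1ccc(OCOC)cc1)c1cc(Br)c(OCOC)cc1O | intermediate
7 | (3R)-3-[5-bromo-2,4-bis(methoxymethoxy)phenyl]-N-methoxy-3-[4-(methoxymethoxy)phenyl]-N-methylpropanamide | CON(C)C(=O)C[C@H](c1ccc(OCOC)cc1)c1cc(Br)c(OCOC)cc1OCOC | intermediate
8 | 4-bromo-3-methoxyphenol | COc1cc(O)ccc1Br | starting material
9 | 1-bromo-2-methoxy-4-(methoxymethoxy)benzene | COCOc1ccc(Br)c(OC)c1 | intermediate
10 | [2-methoxy-4-(methoxymethoxy)phenyl]magnesium bromide | COCOc1ccc([Mg]Br)c(OC)c1 | intermediate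
11 | (3R)-3-[5-bromo-2,4-bis(methoxymethoxy)phenyl]-1-[2-methoxy-4-(methoxymethoxy)phenyl]-3-[4-(methoxymethoxy)phenyl]propan-1-one | COCOc1ccc(C(=O)C[C@H](c2ccc(OCOC)cc2)c2cc(Br)c(OCOC)cc2OCOC)c(OC)c1 | intermediate
12 | hydrazone of ketone 11 | COCOc1ccc(C(=NN)C[C@H](c2ccc(OCOC)cc2)c2cc(Br)c(OCOC)cc2OCOC)c(OC)c1 | intermediate
13 | 1-bromo-5-[(1R)-3-[2-methoxy-4-(methoxymethoxy)phenyl]-1-[4-(methoxymethoxy)phenyl]propyl]-2,4-bis(methoxymethoxy)benzene | COCOc1ccc(CC[C@H](c2ccc(OCOC)cc2)c2cc(Br)c(OCOC)cc2OCOC)c(OC)c1 | intermediate
14 | {5-[(1R)-3-[2-methoxy-4-(methoxymethoxy)phenyl]-1-[4-(methoxymethoxy)phenyl]propyl]-2,4-bis(methoxymethoxy)phenyl}lithium | COCOc1ccc(CC[C@H](c2ccc(OCOC)cc2)c2cc([Li])c(OCOC)cc2OCOC)c(OC)c1 | intermediate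
15 | 1-{5-[(1R)-3-[2-methoxy-4-(methoxymethoxy)phenyl]-1-[4-(methoxymethoxy)phenyl]propyl]-2,4-bis(methoxymethoxy)phenyl}ethan-1-one | COCOc1ccc(CC[C@H](c2ccc(OCOC)cc2)c2cc(C(C)=O)c(OCOC)cc2OCOC)c(OC)c1 | intermediate
16 | 5-hydroxy-2-methoxybenzaldehyde | COc1ccc(O)cc1C=O | starting material
17 | 2-methoxy-5-(methoxymethoxy)benzaldehyde | COCOc1ccc(OC)c(C=O)c1 | intermediate
18 | (2E)-3-[2-methoxy-5-(methoxymethoxy)phenyl]-1-{5-[(1R)-3-[2-methoxy-4-(methoxymethoxy)phenyl]-1-[4-(methoxymethoxy)phenyl]propyl]-2,4-bis(methoxymethoxy)phenyl}prop-2-en-1-one | COCOc1ccc(CC[C@H](c2ccc(OCOC)cc2)c2cc(C(=O)/C=C/c3cc(OCOC)ccc3OC)c(OCOC)cc2OCOC)c(OC)c1 | intermediate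
19 | (2E)-1-{2,4-dihydroxy-5-[(1R)-3-(4-hydroxy-2-methoxyphenyl)-1-(4-hydroxyphenyl)propyl]phenyl}-3-(5-hydroxy-2-methoxyphenyl)prop-2-en-1-one | COc1cc(O)ccc1CC[C@H](c1ccc(O)cc1)c1cc(C(=O)/C=C/c2cc(O)ccc2OC)c(O)cc1O | intermediate
20 | (2S)-7-hydroxy-2-(5-hydroxy-2-methoxyphenyl)-6-[(1R)-3-(4-hydroxy-2-methoxyphenyl)-1-(4-hydroxyphenyl)propyl]-2,3-dihydro-4H-chromen-4-one | COc1cc(O)ccc1CC[C@H](c1ccc(O)cc1)c1cc2c(cc1O)O[C@H](c1cc(O)ccc1OC)CC2=O | intermediate
21 | (2S,4S)-2-(5-hydroxy-2-methoxyphenyl)-6-[(1R)-3-(4-hydroxy-2-methoxyphenyl)-1-(4-hydroxyphenyl)propyl]-3,4-dihydro-2H-chromene-4,7-diol | COc1cc(O)ccc1CC[C@H](c1ccc(O)cc1)c1cc2c(cc1O)O[C@H](c1cc(O)ccc1OC)C[C@@H]2O | intermediate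
22 | (2S)-2-(5-hydroxy-2-methoxyphenyl)-6-[(1R)-3-(4-hydroxy-2-methoxyphenyl)-1-(4-hydroxyphenyl)propyl]-3,4-dihydro-2H-chromen-7-ol | COc1cc(O)ccc1CC[C@H](c1ccc(O)cc1)c1cc2c(cc1O)O[C@H](c1cc(O)ccc1OC)CC2 | target

## Step count and risks

Total: 15 steps. Longest linear sequence: 13 steps from 1 (steps 1–5, 7–9, 11–15); steps 6 and 10 prepare the side fragments 9 and 17.

**Step 13 (key step).** The most likely failure is that the enzyme does not accept 19 because the C5' substituent finds no room, so that only the slow, unselective background closure takes place. The first response stays within the idea (enzyme panel, mutagenesis, as in the step). The fallback with known chemistry sets out from 19: heating with NaOAc in aqueous ethanol closes the ring without control to the C2-epimeric flavanone mixture F1. A Noyori-type asymmetric transfer hydrogenation with RuCl[(S,S)-TsDPEN](p-cymene) in HCO2H/Et3N then acts as a kinetic resolution. By analogy with other benzo-fused ketones this catalyst forms the 4S carbinol and should therefore reduce the 2S epimer to the cis alcohol, which is 21, where the route is rejoined. The unreduced (2R)-flavanone epimer F2 is returned to F1 by the same base treatment and recycled.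

**Step 2.** Carborhodation of the electron-rich 7-alkoxycoumarin may be slow, so that protodeboronation of 3 consumes the aryl donor. The fallback sets out from 2 and 3: an oxidative Heck arylation (Pd(OAc)2, 1,10-phenanthroline, O2, DMF) gives 7-(methoxymethoxy)-4-[4-(methoxymethoxy)phenyl]-2H-chromen-2-one F3. A copper hydride asymmetric conjugate reduction (Cu(OAc)2, DTBM-SEGPHOS enantiomer chosen for the 4R product, diethoxymethylsilane, toluene) then delivers hydride instead of aryl to C4 and returns to 4.

**Step 8.** Hot alkali may cause loss of bromine or of an ether group, or base-mediated erosion of the doubly benzylic stereocentre. The fallback sets out from 11: condensation with TsNHNH2 in ethanol gives the tosylhydrazone F4 of ketone 11, and a Caglioti-type reduction with catecholborane followed by NaOAc·3H2O at reflux removes the nitrogen under nearly neutral conditions and returns to 13.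

**Step 12.** Acid may promote non-enzymatic ring closure of the liberated 2'-hydroxychalcone, and the electron-rich rings may capture formaldehyde equivalents during acetal cleavage. The fallback sets out from 15 and moves the deprotection ahead of enone formation: 3 M HCl in methanol gives 1-{2,4-dihydroxy-5-[(1R)-3-(4-hydroxy-2-methoxyphenyl)-1-(4-hydroxyphenyl)propyl]phenyl}ethan-1-one F5. This is condensed with unprotected 16 in concentrated aqueous KOH/ethanol, where the chalcone is held open as its phenoxide, and cold acidification returns to 19.

**Step 15.** Hydrogenolysis may continue into the benzylic O1–C2 bond, which the ortho-methoxy ring B makes more labile, opening ring C. The fallback sets out from 21 and replaces surface hydrogenolysis by ionic hydrogenation (Et3SiH, CF3CO2H, CH2Cl2, -20 °C), in which only the much better stabilised C4 cation forms and is trapped by hydride; it returns directly to 22 and makes no new compound.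

## Further compounds

F1 | step 13 | (2RS)-7-hydroxy-2-(5-hydroxy-2-methoxyphenyl)-6-[(1R)-3-(4-hydroxy-2-methoxyphenyl)-1-(4-hydroxyphenyl)propyl]-2,3-dihydro-4H-chromen-4-one (C2-epimeric mixture) | COc1cc(O)ccc1CC[C@H](c1ccc(O)cc1)c1cc2c(cc1O)OC(c1cc(O)ccc1OC)CC2=O
F2 | step 13 | (2R)-7-hydroxy-2-(5-hydroxy-2-methoxyphenyl)-6-[(1R)-3-(4-hydroxy-2-methoxyphenyl)-1-(4-hydroxyphenyl)propyl]-2,3-dihydro-4H-chromen-4-one | COc1cc(O)ccc1CC[C@H](c1ccc(O)cc1)c1cc2c(cc1O)O[C@@H](c1cc(O)ccc1OC)CC2=O
F3 | step 2 | 7-(methoxymethoxy)-4-[4-(methoxymethoxy)phenyl]-2H-chromen-2-one | COCOc1ccc(cc1)-c1cc(=O)oc2cc(OCOC)ccc12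
F4 | step 8 | 4-methylbenzenesulfonylhydrazone of (3R)-3-[5-bromo-2,4-bis(methoxymethoxy)phenyl]-1-[2-methoxy-4-(methoxymethoxy)phenyl]-3-[4-(methoxymethoxy)phenyl]propan-1-one | COCOc1ccc(C(=NNS(=O)(=O)c2ccc(C)cc2)C[C@H](c2ccc(OCOC)cc2)c2cc(Br)c(OCOC)cc2OCOC)c(OC)c1
F5 | step 12 | 1-{2,4-dihydroxy-5-[(1R)-3-(4-hydroxy-2-methoxyphenyl)-1-(4-hydroxyphenyl)propyl]phenyl}ethan-1-one | COc1cc(O)ccc1CC[C@H](c1ccc(O)cc1)c1cc(C(C)=O)c(O)cc1O
F0 | step 15 | none | none
A1 | alternative 1 | (5S)-7-[4-(benzyloxy)-2-methoxyphenyl]-5-[4-(benzyloxy)phenyl]-1-methoxy-1,3-bis(trimethylsilyloxy)hepta-1,3-diene (enol ether geometry not fixed) | COc1cc(OCc2ccccc2)ccc1CC[C@H](c1ccc(OCc2ccccc2)cc1)C=C(O[Si](C)(C)C)C=C(OC)O[Si](C)(C)C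
A2 | alternative 1 | (5R)-5-[5-(benzyloxy)-2-methoxyphenyl]-5-[(tert-butyldimethylsilyl)oxy]pent-1-yn-3-one | C#CC(=O)C[C@@H](O[Si](C)(C)C(C)(C)C)c1cc(OCc2ccccc2)ccc1OC
A3 | alternative 1 | (3R)-3-[5-(benzyloxy)-2-methoxyphenyl]-1-{5-[(1R)-3-[4-(benzyloxy)-2-methoxyphenyl]-1-[4-(benzyloxy)phenyl]propyl]-2,4-dihydroxyphenyl}-3-[(tert-butyldimethylsilyl)oxy]propan-1-one | COc1cc(OCc2ccccc2)ccc1CC[C@H](c1ccc(OCc2ccccc2)cc1)c1cc(C(=O)C[C@@H](O[Si](C)(C)C(C)(C)C)c2cc(OCc3ccccc3)ccc2OC)c(O)cc1O
A4 | alternative 2 | 1-(benzyloxy)-2-[(1R)-3-[4-(benzyloxy)-2-methoxyphenyl]-1-[4-(benzyloxy)phenyl]propyl]-5-{[(1S)-1-[5-(benzyloxy)-2-methoxyphenyl]prop-2-yn-1-yl]oxy}benzene | COc1cc(OCc2ccccc2)ccc1CC[C@H](c1ccc(OCc2ccccc2)cc1)c1ccc(O[C@H](c2cc(OCc3ccccc3)ccc2OC)C#C)cc1OCc1ccccc1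
A5 | alternative 2 | (2S)-7-(benzyloxy)-2-[5-(benzyloxy)-2-methoxyphenyl]-6-[(1R)-3-[4-(benzyloxy)-2-methoxyphenyl]-1-[4-(benzyloxy)phenyl]propyl]-2H-chromene | COc1cc(OCc2ccccc2)ccc1CC[C@H](c1ccc(OCc2ccccc2)cc1)c1cc2c(cc1OCc1ccccc1)O[C@H](c1cc(OCc3ccccc3)ccc1OC)C=C2
A6 | alternative 3 | 5-(benzyloxy)-4-[(1R)-3-[4-(benzyloxy)-2-methoxyphenyl]-1-[4-(benzyloxy)phenyl]propyl]-2-(hydroxymethyl)phenol | COc1cc(OCc2ccccc2)ccc1CC[C@H](c1ccc(OCc2ccccc2)cc1)c1cc(CO)c(O)cc1OCc1ccccc1
A7 | alternative 3 | 4-(benzyloxy)-2-ethenyl-1-methoxybenzene | C=Cc1cc(OCc2ccccc2)ccc1OC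
A8 | alternative 3 | (2S)-7-(benzyloxy)-2-[5-(benzyloxy)-2-methoxyphenyl]-6-[(1R)-3-[4-(benzyloxy)-2-methoxyphenyl]-1-[4-(benzyloxy)phenyl]propyl]-3,4-dihydro-2H-chromene | COc1cc(OCc2ccccc2)ccc1CC[C@H](c1ccc(OCc2ccccc2)cc1)c1cc2c(cc1OCc1ccccc1)O[C@H](c1cc(OCc3ccccc3)ccc1OC)CC2
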